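**Retrosynthetic overview**
1. Feature used: in each flavone half the benzo ring A (C4a, C5, C6, C7, C8, C8a) is a 1,3-dioxygenated benzene fused to the pyranone ring C, with OH on C5 beside C4a, the second oxygen on C7, CH at C6 and C8, and O1 on C8a. A ketene carbon (C5), the two carbons of an ynol ether (C6, C7) and a diazo carbon (C8) map onto this pattern.
2. Both rings A are removed together (cuts at C4a–C5, C5–C6 and C7–C8 in each half), leading to a diaryl ether that carries two 6-aryl-4-pyranones with a diazoacetyl group on the future C8a, and to (triisopropylsiloxy)acetylene.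
3. The diazo ketones come from the bis(4-pyranone-2-carboxylic acid); each ring C is closed by acid from a 6-aryl-2,4,6-trioxohexanoate.
4. The trioxo esters are built by two Claisen condensations (ethyl acetate, then diethyl oxalate) on a bis(acetophenone) whose C3'–O–C4''' diaryl ether bond is made first by SNAr between the two ring B precursors.
5. Order of ring formation: rings B are purchased, the two rings C are closed in step 4, the two rings A in step 8; desilylation then gives the target.

Key step: step 8

Remark: the target has no stereocentre. From step 2 onward every step acts on both halves of the diaryl ether at once, so two molecules each of ethyl acetate, diethyl oxalate, diazomethane and the siloxyalkyne are built into one molecule of substrate. Diazomethane for step 6 is generated from N-methyl-N-nitroso-p-toluenesulfonamide and KOH and used in ether. (Triisopropylsiloxy)acetylene is not an article of commerce and is made in step 7.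

**Step 1**
Reactants: 1 3-hydroxy-4-methoxyacetophenone; 2 4-fluoroacetophenone
Product: 3 1-[3-(4-acetylphenoxy)-4-methoxyphenyl]ethanone (the bis(acetophenone))
Conditions: K2CO3, DMAc, 140 °C
Reagents that add atoms: none
Why: Nucleophilic aromatic substitution (addition–elimination) of the phenoxide on the fluoride para to the activating acetyl group forms the C3'–O–C4''' diaryl ether bond, fluoride being the best leaving group for this mechanism.

**Step 2**
Reactants: 3 bis(acetophenone); 4 ethyl acetate (two molecules, one for each acetyl group)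
Product: 5 1-{4-methoxy-3-[4-(3-oxobutanoyl)phenoxy]phenyl}butane-1,3-dione (the bis(1,3-diketone))
Conditions: 4 (6 equiv), NaH (5 equiv), THF, reflux; then aq. HCl
Reagents that add atoms: ethyl acetate (second molecule of 4) CC(=O)OCC
Why: Crossed Claisen condensation of each aryl methyl ketone enolate with one molecule of ethyl acetate is driven to completion by deprotonation of the β-diketone that forms, as in the preparation of benzoylacetone.

**Step 3**
Reactants: 5 bis(1,3-diketone); 6 diethyl oxalate (two molecules, one for each diketone arm)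
Product: 7 ethyl 6-{3-[4-(6-ethoxy-3,5,6-trioxohexanoyl)phenoxy]-4-methoxyphenyl}-2,4,6-trioxohexanoate (the bis(trioxo ester), drawn as the keto form)
Conditions: 6 (3 equiv), NaOEt (5 equiv), EtOH, 0 °C to reflux; then cold aq. HCl
Reagents that add atoms: diethyl oxalate (second molecule of 6) CCOC(=O)C(=O)OCC
Why: Claisen condensation under equilibrating ethoxide conditions places one ethoxalyl group, from one molecule of diethyl oxalate, on the terminal methyl of each of the two diketone arms, because acylation at the central carbon is reversible and only the terminal product is held as a doubly deprotonated species, as in the preparation of acetonedioxalic ester.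

**Step 4**
Reactants: 7 bis(trioxo ester)
Product: 9 6-{3-[4-(6-carboxy-4-oxo-4H-pyran-2-yl)phenoxy]-4-methoxyphenyl}-4-oxo-4H-pyran-2-carboxylic acid (the bis(pyranone acid)), via bis(pyranone ethyl ester) 8 (not isolated)
Conditions: conc. HCl, AcOH, reflux
Reagents that add atoms: water O
Why: Acid-catalysed cyclodehydration of a 1,3,5-tricarbonyl chain (enol oxygen of the aryl ketone onto the C2 ketone, loss of water) is the classical 4-pyranone synthesis used for chelidonic and comanic acids, and the same hot aqueous acid hydrolyses the esters without the ring opening that hydroxide would cause.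

**Step 5**
Reactants: 9 bis(pyranone acid)
Product: 10 6-{3-[4-(6-chlorocarbonyl-4-oxo-4H-pyran-2-yl)phenoxy]-4-methoxyphenyl}-4-oxo-4H-pyran-2-carbonyl chloride (the bis(acid chloride), used crude)
Conditions: (COCl)2, DMF (cat.), CH2Cl2, 0 °C to rt; evaporation
Reagents that add atoms: oxalyl chloride O=C(Cl)C(=O)Cl
Why: Acid chloride formation through the chloroiminium species from oxalyl chloride and DMF runs under non-basic conditions that leave the pyranone rings and the aryl ethers intact, as in the preparation of chromone-2-carbonyl chlorides.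

**Step 6**
Reactants: 10 bis(acid chloride)
Product: 11 2-(diazoacetyl)-6-{3-[4-(6-diazoacetyl-4-oxo-4H-pyran-2-yl)phenoxy]-4-methoxyphenyl}-4H-pyran-4-one (the bis(diazo ketone))
Conditions: CH2N2 (excess), Et2O–THF, 0 °C
Reagents that add atoms: diazomethane (two molecules, one for each acid chloride) C=[N+]=[N-].C=[N+]=[N-]
Why: Acylation of diazomethane by an acid chloride (first stage of the Arndt–Eistert sequence) is fast at 0 °C, the excess diazomethane takes up the HCl as chloromethane so that no chloromethyl ketone forms, and the short cold reaction keeps dipolar cycloaddition to the pyranone double bonds in check.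

**Step 7**
Reactants: 12 acetylene; 13 chlorotriisopropylsilane
Product: 16 (triisopropylsiloxy)acetylene, via lithium acetylide 14 (not isolated), via lithium ethynolate 15 (not isolated)
Conditions: acetylene (excess), n-BuLi, THF, −78 °C; t-BuOOLi (from t-BuOOH, LiN(SiMe3)2), −78 to −25 °C; iPr3SiCl, −78 °C to rt
Reagents that add atoms: tert-butyl hydroperoxide (source of the oxygen atom) CC(C)(C)OO; n-butyllithium (source of the lithium of 14 and 15) [Li]CCCC
Why: Electrophilic oxygen transfer from lithium tert-butyl peroxide to a lithium acetylide (oxidation of acetylides to ynolates), followed by silylation that the bulky triisopropylsilyl chloride directs to oxygen, is the established route from terminal alkynes to 1-siloxyalkynes and is applied here to acetylene itself, kept in excess and cold so that the monolithium acetylide does not disproportionate.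

**Step 8**
Reactants: 11 bis(diazo ketone); 16 (triisopropylsiloxy)acetylene (two molecules, one for each ring A)
Product: 21 7,7''-bis-O-(triisopropylsilyl)-4'-O-methylochnaflavone, via bis(pyranonylketene) 17 (not isolated), via bis(siloxycyclobutenone) 18 (not isolated), via bis(dienylketene) 19 (not isolated), via bis(cyclohexadienone) 20 (not isolated)
Conditions: 16 (4 equiv), hν (405 nm LED), ClCH2CH2Cl, 20 °C; then 80 °C
Reagents that add atoms: (triisopropylsiloxy)acetylene (second molecule of 16) C#CO[Si](C(C)C)(C(C)C)C(C)C
Why: Light at the long-wavelength edge of the diazo ketone absorption expels N2 from each diazoacetyl group and the pyranonyl group shifts to the carbene carbon (Wolff rearrangement), so that the former diazo carbon (later C8) becomes bonded to the pyranone carbon that is C8a and the former carbonyl carbon (later C5) becomes the ketene carbon of 17. Each ketene adds one molecule of 16 in a (2+2) cycloaddition in which the nucleophilic unsubstituted alkyne carbon bonds to the electrophilic ketene carbon (C5–C6) and the siloxy-bearing carbon bonds to the ketene CH (C7–C8), giving the 4-pyranonyl-3-siloxycyclobutenone 18, which at 80 °C opens by reversible 4π electrocyclic cleavage to the dienylketene 19. Each ring A is then closed by a thermal 6π electrocyclization of the isomer of 19 in which the pyranonyl group is cis to the ketenyl carbon, the ketene carbon bonding to the only free neighbouring position, the pyranone CH that becomes C4a (C4a–C5), and the resulting 1,3-diketone 20 enolizes to the hydrogen-bonded C5 phenol. The closest known reaction type is the Danheiser benzannulation in its photochemical diazo ketone form with siloxyalkynes, established for aryl and heteroaryl (for instance 2-furyl) diazomethyl ketones; this pyranone substrate is a new member of that class and carries the uncertainty of the route. No stereocentre remains in 21, since those of 18 and 20 are transient and are erased by ring opening and enolization. The step needs regioselectivity in the (2+2) event, secured by the oxygen-induced polarization of the ynol ether so that oxygen ends on C7 and not on C6, and chemoselectivity between the two chromophores, secured by irradiating at 405 nm where the aryl pyranone is transparent and by an excess of 16 that traps each ketene as it forms.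

**Step 9**
Reactants: 21 7,7''-bis-O-(triisopropylsilyl)-4'-O-methylochnaflavone
Product: 22 4'-O-methylochnaflavone
Conditions: Bu4NF, AcOH, THF, 0 °C
Reagents that add atoms: none
Why: Fluoride cleaves the two aryl silyl ethers by attack at silicon (desilylation) while acetic acid buffers the phenoxides, and the methyl ether, the diaryl ether and the flavone rings are inert to these conditions.

**Compound list**
1 | 3-hydroxy-4-methoxyacetophenone | CC(=O)c1ccc(OC)c(O)c1 | starting material
2 | 4-fluoroacetophenone | CC(=O)c1ccc(F)cc1 | starting material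
3 | 1-[3-(4-acetylphenoxy)-4-methoxyphenyl]ethanone | COc1ccc(C(C)=O)cc1Oc1ccc(C(C)=O)cc1 | intermediate
4 | ethyl acetate | CC(=O)OCC | starting material
5 | 1-{4-methoxy-3-[4-(3-oxobutanoyl)phenoxy]phenyl}butane-1,3-dione | COc1ccc(C(=O)CC(C)=O)cc1Oc1ccc(C(=O)CC(C)=O)cc1 | intermediate
6 | diethyl oxalate | CCOC(=O)C(=O)OCC | starting material
7 | ethyl 6-{3-[4-(6-ethoxy-3,5,6-trioxohexanoyl)phenoxy]-4-methoxyphenyl}-2,4,6-trioxohexanoate | COc1ccc(C(=O)CC(=O)CC(=O)C(=O)OCC)cc1Oc1ccc(C(=O)CC(=O)CC(=O)C(=O)OCC)cc1 | intermediate
8 | ethyl 6-{3-[4-(6-ethoxycarbonyl-4-oxo-4H-pyran-2-yl)phenoxy]-4-methoxyphenyl}-4-oxo-4H-pyran-2-carboxylate | COc1ccc(-c2cc(=O)cc(C(=O)OCC)o2)cc1Oc1ccc(-c2cc(=O)cc(C(=O)OCC)o2)cc1 | intermediate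
9 | 6-{3-[4-(6-carboxy-4-oxo-4H-pyran-2-yl)phenoxy]-4-methoxyphenyl}-4-oxo-4H-pyran-2-carboxylic acid | COc1ccc(-c2cc(=O)cc(C(=O)O)o2)cc1Oc1ccc(-c2cc(=O)cc(C(=O)O)o2)cc1 | intermediate
10 | 6-{3-[4-(6-chlorocarbonyl-4-oxo-4H-pyran-2-yl)phenoxy]-4-methoxyphenyl}-4-oxo-4H-pyran-2-carbonyl chloride | COc1ccc(-c2cc(=O)cc(C(=O)Cl)o2)cc1Oc1ccc(-c2cc(=O)cc(C(=O)Cl)o2)cc1 | intermediate
11 | 2-(diazoacetyl)-6-{3-[4-(6-diazoacetyl-4-oxo-4H-pyran-2-yl)phenoxy]-4-methoxyphenyl}-4H-pyran-4-one | COc1ccc(-c2cc(=O)cc(C(=O)C=[N+]=[N-])o2)cc1Oc1ccc(-c2cc(=O)cc(C(=O)C=[N+]=[N-])o2)cc1 | intermediate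
12 | acetylene | C#C | starting material
13 | chlorotriisopropylsilane | CC(C)[Si](Cl)(C(C)C)C(C)C | starting material
14 | lithium acetylide | [Li+].[C-]#C | intermediate
15 | lithium ethynolate | [Li+].[O-]C#C | intermediate
16 | (triisopropylsiloxy)acetylene (ethynyl triisopropylsilyl ether) | C#CO[Si](C(C)C)(C(C)C)C(C)C | intermediate
17 | bis(ketene): compound 11 with each diazoacetyl group replaced by a 2-oxoethenyl (CH=C=O) group | COc1ccc(-c2cc(=O)cc(C=C=O)o2)cc1Oc1ccc(-c2cc(=O)cc(C=C=O)o2)cc1 | intermediate
18 | bis(cyclobutenone): each pyranone C2 bears a 4-oxo-2-(triisopropylsiloxy)cyclobut-2-en-1-yl group (mixture of diastereomers, configuration undefined) | COc1ccc(-c2cc(=O)cc(C3C(=O)C=C3O[Si](C(C)C)(C(C)C)C(C)C)o2)cc1Oc1ccc(-c2cc(=O)cc(C3C(=O)C=C3O[Si](C(C)C)(C(C)C)C(C)C)o2)cc1 | intermediate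
19 | bis(dienylketene): each pyranone C2 bears a 4-oxo-2-(triisopropylsiloxy)buta-1,3-dien-1-yl group, pyranonyl cis to the ketenyl carbon | COc1ccc(-c2cc(=O)cc(/C=C(/O[Si](C(C)C)(C(C)C)C(C)C)\C=C=O)o2)cc1Oc1ccc(-c2cc(=O)cc(/C=C(/O[Si](C(C)C)(C(C)C)C(C)C)\C=C=O)o2)cc1 | intermediate
20 | bis(cyclohexadienone): keto tautomer of 21, each half a 2-aryl-7-(triisopropylsiloxy)-4aH-chromene-4,5-dione (C4a configuration undefined) | COc1ccc(C2=CC(=O)C3C(=O)C=C(O[Si](C(C)C)(C(C)C)C(C)C)C=C3O2)cc1Oc1ccc(C2=CC(=O)C3C(=O)C=C(O[Si](C(C)C)(C(C)C)C(C)C)C=C3O2)cc1 | intermediate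
21 | 7,7''-bis-O-(triisopropylsilyl)-4'-O-methylochnaflavone | COc1ccc(-c2cc(=O)c3c(O)cc(O[Si](C(C)C)(C(C)C)C(C)C)cc3o2)cc1Oc1ccc(-c2cc(=O)c3c(O)cc(O[Si](C(C)C)(C(C)C)C(C)C)cc3o2)cc1 | intermediate
22 | 4'-O-methylochnaflavone | COc1ccc(-c2cc(=O)c3c(O)cc(O)cc3o2)cc1Oc1ccc(-c2cc(=O)c3c(O)cc(O)cc3o2)cc1 | target

**Step count**
Total: 9 steps. Longest linear sequence: 8 steps (steps 1 to 6, 8 and 9); step 7 is a one-step branch.

**Steps most likely to fail**

Step 8 (double benzannulation). The aryl pyranone may itself be photolysed, the ketenes may be intercepted by traces of water or by the first-formed phenol, or only one of the two ends may annulate. In that case ring A would be brought in ready-made. The fallback sets out from the bis(acetophenone) 3, which would be C-acylated with diethyl carbonate and NaH in toluene to the bis(β-keto ester) ethyl 3-{3-[4-(3-ethoxy-3-oxopropanoyl)phenoxy]-4-methoxyphenyl}-3-oxopropanoate F1. F1 would then be heated with phloroglucinol without solvent (about 240 °C, or under microwave irradiation), a Mentzer-type thermal condensation of a phenol with a β-keto ester that is known to give 5,7-dihydroxyflavones directly. The route is rejoined at the target 22.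

Step 7 (siloxyalkyne). Lithium acetylide may disproportionate before it is oxidized, the ynolate may be silylated on carbon to a silylketene, or the small ynol ether may be lost or hydrolysed on isolation. The oxygen substituent of the ketenophile would then be changed from silyl to tert-butyl. KOtBu and trichloroethylene would give (E)-1,2-dichlorovinyl tert-butyl ether F2, and n-BuLi (2 equiv) followed by methanol would give tert-butoxyacetylene F3 (dichlorovinyl ether route to ynol ethers). The fallback sets out from the bis(diazo ketone) 11, which would be annulated with F3 as in step 8 (irradiation at room temperature, removal of the excess of F3 under vacuum, then 80 °C) to 7,7''-di-O-tert-butyl-4'-O-methylochnaflavone F4. CF3CO2H in CH2Cl2 would then remove both tert-butyl groups and leave the 4'-methyl ether untouched, rejoining the route at 22.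

Step 3 (double oxalylation). Acylation may occur at the central carbon of the diketones, only one arm may condense, or retro-Claisen cleavage may intervene. The central carbon would then be taken out of play. The fallback sets out from the bis(1,3-diketone) 5, which would be condensed with pyrrolidine (toluene, removal of water) to the bis(enaminone) (E)-1-{4-methoxy-3-[4-((E)-3-(pyrrolidin-1-yl)but-2-enoyl)phenoxy]phenyl}-3-(pyrrolidin-1-yl)but-2-en-1-one F5, whose only acidic position is the terminal methyl. LiN(SiMe3)2 and diethyl oxalate in THF at −78 °C would acylate it there (γ-acylation of enaminone anions, a known entry to 4-pyranones) to the bis(γ-oxalyl enaminone) ethyl 6-{3-[4-(6-ethoxy-5,6-dioxo-3-(pyrrolidin-1-yl)hex-2-enoyl)phenoxy]-4-methoxyphenyl}-2,6-dioxo-4-(pyrrolidin-1-yl)hex-4-enoate F6. Hot HCl/AcOH would hydrolyse the enamines, close both pyranones and cleave the esters, rejoining the route at the bis(pyranone acid) 9.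

**Further compounds**
F1 | step 8 | ethyl 3-{3-[4-(3-ethoxy-3-oxopropanoyl)phenoxy]-4-methoxyphenyl}-3-oxopropanoate | COc1ccc(C(=O)CC(=O)OCC)cc1Oc1ccc(C(=O)CC(=O)OCC)cc1
F2 | step 7 | (E)-1,2-dichlorovinyl tert-butyl ether | Cl/C=C(/Cl)OC(C)(C)C
F3 | step 7 | tert-butoxyacetylene | C#COC(C)(C)C
F4 | step 7 | 7,7''-di-O-tert-butyl-4'-O-methylochnaflavone | COc1ccc(-c2cc(=O)c3c(O)cc(OC(C)(C)C)cc3o2)cc1Oc1ccc(-c2cc(=O)c3c(O)cc(OC(C)(C)C)cc3o2)cc1
F5 | step 3 | (E)-1-{4-methoxy-3-[4-((E)-3-(pyrrolidin-1-yl)but-2-enoyl)phenoxy]phenyl}-3-(pyrrolidin-1-yl)but-2-en-1-one | COc1ccc(C(=O)/C=C(\C)N2CCCC2)cc1Oc1ccc(C(=O)/C=C(\C)N2CCCC2)cc1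
F6 | step 3 | ethyl 6-{3-[4-(6-ethoxy-5,6-dioxo-3-(pyrrolidin-1-yl)hex-2-enoyl)phenoxy]-4-methoxyphenyl}-2,6-dioxo-4-(pyrrolidin-1-yl)hex-4-enoate | COc1ccc(C(=O)/C=C(\CC(=O)C(=O)OCC)N2CCCC2)cc1Oc1ccc(C(=O)/C=C(\CC(=O)C(=O)OCC)N2CCCC2)cc1
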